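**Retrosynthetic overview**

1. The acid is taken back to a 2‑hydroxyethyl arm on C3 (late oxidation) and the C4 methyl to an exocyclic methylene (diimide reduction), which comes from a ring enal by tosylhydrazone reduction with a 1,3‑shift of the double bond.
2. Key disconnection: the 3,6‑dihydro‑1,2‑dioxine‑4‑carbaldehyde is cut at O2–C3 and at C4=C5 into a tertiary α‑hydroperoxy aldehyde and a simple (E)‑enal; forward, an amine‑catalysed peroxide conjugate addition is followed by an aldol condensation in which the C4–C5 bond closes the ring.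
3. Enabling feature: in the ring O1–O2–C3–C4–C5–C6, C5 is an unsubstituted CH2 between the fully substituted peroxy carbon C6 and C4, and C4 carries a one‑carbon branch. C5 can therefore be the formyl carbon of a non‑enolisable aldehyde that already holds O1–O2 on C6, while C4 and its methyl carbon are the α‑ and formyl carbons of an enal whose β‑carbon is C3.
4. The hydroperoxy aldehyde comes from a Sharpless epoxide of an (E)‑allylic alcohol by perhydrolysis at the tertiary carbon with inversion (sets C6) and glycol cleavage; the allylic alcohol comes from (R)‑citronellal (side‑chain stereocentre) by cross‑metathesis, hydrogenation, alkyne formation and carboalumination.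
5. Rings: the oxirane made in step 5 is opened in step 6; the 1,2‑dioxane, the only ring of the target, is formed once, in step 9.

Key step: step 9

Assumption: compounds 1, 2, 12 and 13 are taken as commercial, and the (R) amine catalyst in step 9 is chosen on the usual model in which the diphenyl(silyloxy)methyl group shields one face of the (E)‑iminium ion (the (S) catalyst would be used if the opposite sense were found).

**Route**

Step 1
Reactants: 1 (R)‑citronellal; 2 6‑phenylhex‑1‑ene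
Product: 3 (3R)‑3‑methyl‑11‑phenylundec‑6‑enal (E/Z mixture; E isomer drawn)
Conditions: second‑generation Grubbs catalyst RuCl2(=CHPh)(PCy3)(H2IMes) (cat.), CH2Cl2, 40 °C
Reagents that add atoms: none
Why: Olefin cross‑metathesis between the prenyl‑type trisubstituted alkene of 1 and the terminal alkene of 2 should release 2‑methylpropene and join the chain, the stereocentre being remote and the alkene geometry irrelevant because the double bond is hydrogenated next.

Step 2
Reactants: 3 (3R)‑3‑methyl‑11‑phenylundec‑6‑enal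
Product: 4 (3R)‑3‑methyl‑11‑phenylundecanal
Conditions: H2 (1 atm), Pd/C, EtOAc, rt
Reagents that add atoms: none
Why: Heterogeneous catalytic hydrogenation should saturate the isolated disubstituted alkene much faster than it reduces the aliphatic aldehyde or the arene.

Step 3
Reactants: 4 (3R)‑3‑methyl‑11‑phenylundecanal
Product: 5 (4R)‑4‑methyl‑12‑phenyldodec‑1‑yne
Conditions: dimethyl (1‑diazo‑2‑oxopropyl)phosphonate, K2CO3, MeOH, 0 °C → rt
Reagents that add atoms: dimethyl (1‑diazo‑2‑oxopropyl)phosphonate, COP(=O)(OC)C(=[N+]=[N-])C(C)=O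
Why: Ohira–Bestmann homologation (Seyferth–Gilbert type) should turn the aldehyde into the terminal alkyne under mild carbonate conditions, and the β‑stereocentre cannot epimerise.

Step 4
Reactants: 5 (4R)‑4‑methyl‑12‑phenyldodec‑1‑yne
Product: 8 (2E,5R)‑3,5‑dimethyl‑13‑phenyltridec‑2‑en‑1‑ol, via alkenylalane 6 (not isolated), via lithium alanate 7 (not isolated)
Conditions: AlMe3, Cp2ZrCl2 (cat.), CH2Cl2, 0 °C → rt; then n‑BuLi, THF, −78 °C; then (CH2O)n, −78 °C → rt; aq. HCl work‑up
Reagents that add atoms: trimethylaluminium, C[Al](C)C; formaldehyde (from paraformaldehyde), C=O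
Why: Zirconium‑catalysed syn‑carboalumination of the terminal alkyne places methyl on the internal and aluminium on the terminal carbon, and the derived alanate should add to formaldehyde with retention of alkene geometry, so that the (E)‑trisubstituted allylic alcohol results.

Step 5
Reactants: 8 (2E,5R)‑3,5‑dimethyl‑13‑phenyltridec‑2‑en‑1‑ol
Product: 9 {(2S,3S)‑3‑methyl‑3‑[(2R)‑2‑methyl‑10‑phenyldecyl]oxiran‑2‑yl}methanol
Conditions: Ti(OiPr)4 (cat.), L‑(+)‑diethyl tartrate (cat.), t‑BuOOH, 4 Å molecular sieves, CH2Cl2, −20 °C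
Reagents that add atoms: tert‑butyl hydroperoxide, CC(C)(C)OO
Why: Sharpless asymmetric epoxidation delivers oxygen under reagent control to one face of the (E)‑allylic alcohol, which should give the (2S,3S) epoxide irrespective of the remote side‑chain centre.

Step 6
Reactants: 9 {(2S,3S)‑3‑methyl‑3‑[(2R)‑2‑methyl‑10‑phenyldecyl]oxiran‑2‑yl}methanol
Product: 10 (2S,3R,5R)‑3‑hydroperoxy‑3,5‑dimethyl‑13‑phenyltridecane‑1,2‑diol
Conditions: H2O2 (anhydrous, in Et2O), H3PMo12O40 (cat.), Et2O, rt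
Reagents that add atoms: hydrogen peroxide, OO
Why: Polyoxomolybdate‑catalysed perhydrolysis of the epoxide (acid‑type SN2‑like ring opening by H2O2) should occur at the tertiary oxirane carbon with inversion, which sets the (3R) tertiary hydroperoxide that becomes C6 of the target.

Step 7
Reactants: 10 (2S,3R,5R)‑3‑hydroperoxy‑3,5‑dimethyl‑13‑phenyltridecane‑1,2‑diol
Product: 11 (2R,4R)‑2‑hydroperoxy‑2,4‑dimethyl‑12‑phenyldodecanal
Conditions: NaIO4, THF/pH 7 buffer, 0 °C; crude product used at once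
Reagents that add atoms: none
Why: Periodate glycol cleavage should excise the hydroxymethyl carbon and leave the hydroperoxide and the non‑epimerisable α‑carbon untouched, the labile α‑hydroperoxy aldehyde being used at once.

Step 8
Reactants: 12 3‑[(tert‑butyldimethylsilyl)oxy]propanal; 13 (triphenylphosphoranylidene)acetaldehyde
Product: 14 (2E)‑5‑[(tert‑butyldimethylsilyl)oxy]pent‑2‑enal
Conditions: toluene, 80 °C
Reagents that add atoms: none
Why: Wittig reaction of the stabilised formyl ylide with the aldehyde should give the (E)‑enal.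

Step 9
Reactants: 11 (2R,4R)‑2‑hydroperoxy‑2,4‑dimethyl‑12‑phenyldodecanal; 14 (2E)‑5‑[(tert‑butyldimethylsilyl)oxy]pent‑2‑enal
Product: 17 (3S,6R)‑3‑{2‑[(tert‑butyldimethylsilyl)oxy]ethyl}‑6‑methyl‑6‑[(2R)‑2‑methyl‑10‑phenyldecyl]‑3,6‑dihydro‑1,2‑dioxine‑4‑carbaldehyde, via peroxy dialdehyde 15 (not isolated), via aldol adduct 16 (not isolated)
Conditions: (R)‑α,α‑diphenylprolinol trimethylsilyl ether (20 mol%), 2‑nitrobenzoic acid (20 mol%), 4 Å molecular sieves, toluene, −20 °C → 0 °C
Reagents that add atoms: none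
Why: Proposed new method: the amine condenses with enal 14 to an (E)‑iminium ion, the hydroperoxy oxygen of 11 adds to its β‑carbon (C3) to give the enamine of 15, and this enamine attacks the formyl carbon (C5) of the same molecule, forming the C4–C5 bond and closing the 1,2‑dioxane as aldol 16, which loses water through the iminium/enamine manifold to release 17 and the catalyst. The closest known reaction type is the amine‑catalysed oxa‑Michael/aldol condensation of 2‑hydroxybenzaldehydes with enals to 2H‑chromene‑3‑carbaldehydes, together with the amine‑catalysed enantioselective conjugate addition of alkyl hydroperoxides to enals; new here are a hydroperoxide as the tethered nucleophile and an aliphatic α‑peroxy aldehyde as the aldol acceptor. The ring is closed in a 6‑(enolexo)‑exo‑trig aldol addition, with O1–O2 as the tether between C3 and C6. C3 is the only new stereocentre and is set by the catalyst, whose diphenyl(silyloxy)methyl group shields one face of the iminium β‑carbon so that the (R) catalyst should give (3S), while C6 and the side‑chain centre are carried through unchanged. The step needs the enamine to add to C=O and not to attack the O–O bond (Weitz–Scheffer epoxide formation), and needs 11 to act only as acceptor; this is secured because the formyl group of 11 sits on a fully substituted carbon (no α‑hydrogen, hence no enamine or self‑aldol), is activated by the α‑peroxy oxygen and is held five atoms from the enamine carbon, and because the final dehydration is irreversible.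

Step 10
Reactants: 17 (3S,6R)‑3‑{2‑[(tert‑butyldimethylsilyl)oxy]ethyl}‑6‑methyl‑6‑[(2R)‑2‑methyl‑10‑phenyldecyl]‑3,6‑dihydro‑1,2‑dioxine‑4‑carbaldehyde
Product: 18 N'‑[(E)‑{(3S,6R)‑3‑{2‑[(tert‑butyldimethylsilyl)oxy]ethyl}‑6‑methyl‑6‑[(2R)‑2‑methyl‑10‑phenyldecyl]‑3,6‑dihydro‑1,2‑dioxin‑4‑yl}methylidene]‑4‑methylbenzenesulfonohydrazide
Conditions: TsNHNH2, THF, rt
Reagents that add atoms: 4‑methylbenzenesulfonohydrazide, Cc1ccc(cc1)S(=O)(=O)NN
Why: Condensation of the unsaturated aldehyde with tosylhydrazide should give the hydrazone without added base, which spares the base‑sensitive 3,6‑dihydro‑1,2‑dioxine.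

Step 11
Reactants: 18 tosylhydrazone of 17
Product: 20 tert‑butyldimethyl{2‑[(3S,6R)‑6‑methyl‑6‑[(2R)‑2‑methyl‑10‑phenyldecyl]‑4‑methylidene‑1,2‑dioxan‑3‑yl]ethoxy}silane, via allylic diazene 19 (not isolated)
Conditions: catecholborane, CHCl3, 0 °C; then NaOAc·3H2O, 0 → 40 °C
Reagents that add atoms: none
Why: Hydride addition to the C=N bond of the α,β‑unsaturated tosylhydrazone, loss of sulfinate to allylic diazene 19 and its retro‑ene loss of N2 (reductive 1,3‑transposition) should move the double bond to the exocyclic position, which turns C5 into the ring CH2 and the former formyl carbon into the methylene that becomes the C4 methyl.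

Step 12
Reactants: 20 tert‑butyldimethyl{2‑[(3S,6R)‑6‑methyl‑6‑[(2R)‑2‑methyl‑10‑phenyldecyl]‑4‑methylidene‑1,2‑dioxan‑3‑yl]ethoxy}silane
Product: 21 tert‑butyl{2‑[(3S,4S,6R)‑4,6‑dimethyl‑6‑[(2R)‑2‑methyl‑10‑phenyldecyl]‑1,2‑dioxan‑3‑yl]ethoxy}dimethylsilane
Conditions: KO2CN=NCO2K, AcOH, MeOH/CH2Cl2, 0 °C → rt
Reagents that add atoms: none
Why: Diimide reduction transfers two hydrogens suprafacially to the 1,1‑disubstituted alkene without touching the O–O bond, and attack on the ring face opposite to both the C3 arm and the C6 decyl chain should place the new C4–H trans and the C4 methyl cis to them, giving (4S).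

Step 13
Reactants: 21 tert‑butyl{2‑[(3S,4S,6R)‑4,6‑dimethyl‑6‑[(2R)‑2‑methyl‑10‑phenyldecyl]‑1,2‑dioxan‑3‑yl]ethoxy}dimethylsilane
Product: 22 2‑[(3S,4S,6R)‑4,6‑dimethyl‑6‑[(2R)‑2‑methyl‑10‑phenyldecyl]‑1,2‑dioxan‑3‑yl]ethan‑1‑ol
Conditions: HF·pyridine, pyridine, THF, 0 °C → rt
Reagents that add atoms: none
Why: Fluoride cleavage of the silyl ether under buffered acidic conditions should free the primary alcohol while avoiding base‑induced Kornblum–DeLaMare opening of the peroxide.

Step 14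
Reactants: 22 2‑[(3S,4S,6R)‑4,6‑dimethyl‑6‑[(2R)‑2‑methyl‑10‑phenyldecyl]‑1,2‑dioxan‑3‑yl]ethan‑1‑ol
Product: 23 2‑[(3S,4S,6R)‑4,6‑dimethyl‑6‑[(2R)‑2‑methyl‑10‑phenyldecyl]‑1,2‑dioxan‑3‑yl]acetic acid
Conditions: TEMPO (cat.), PhI(OAc)2, MeCN/H2O, rt
Reagents that add atoms: water, O
Why: Nitroxyl‑catalysed oxidation should take the primary alcohol through the aldehyde hydrate to the carboxylic acid under neutral conditions that leave the dialkyl peroxide and all four stereocentres untouched.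

**Compound list**

1 | (R)‑citronellal, (3R)‑3,7‑dimethyloct‑6‑enal | C[C@H](CCC=C(C)C)CC=O | starting material
2 | 6‑phenylhex‑1‑ene | C=CCCCCc1ccccc1 | starting material
3 | (3R)‑3‑methyl‑11‑phenylundec‑6‑enal (E/Z mixture; E isomer drawn) | O=CC[C@H](C)CC/C=C/CCCCc1ccccc1 | intermediate
4 | (3R)‑3‑methyl‑11‑phenylundecanal | O=CC[C@H](C)CCCCCCCCc1ccccc1 | intermediate
5 | (4R)‑4‑methyl‑12‑phenyldodec‑1‑yne | C#CC[C@H](C)CCCCCCCCc1ccccc1 | intermediate
6 | alkenylalane, dimethyl[(1E,4R)‑2,4‑dimethyl‑12‑phenyldodec‑1‑en‑1‑yl]alumane (not isolated) | C[Al](C)/C=C(\C)C[C@H](C)CCCCCCCCc1ccccc1 | intermediate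
7 | lithium alanate, lithium butyl(dimethyl)[(1E,4R)‑2,4‑dimethyl‑12‑phenyldodec‑1‑en‑1‑yl]aluminate (not isolated) | [Li+].CCCC[Al-](C)(C)/C=C(\C)C[C@H](C)CCCCCCCCc1ccccc1 | intermediate
8 | (2E,5R)‑3,5‑dimethyl‑13‑phenyltridec‑2‑en‑1‑ol | OC/C=C(\C)C[C@H](C)CCCCCCCCc1ccccc1 | intermediate
9 | {(2S,3S)‑3‑methyl‑3‑[(2R)‑2‑methyl‑10‑phenyldecyl]oxiran‑2‑yl}methanol | OC[C@@H]1O[C@@]1(C)C[C@H](C)CCCCCCCCc1ccccc1 | intermediate
10 | (2S,3R,5R)‑3‑hydroperoxy‑3,5‑dimethyl‑13‑phenyltridecane‑1,2‑diol | OC[C@H](O)[C@](C)(OO)C[C@H](C)CCCCCCCCc1ccccc1 | intermediate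
11 | (2R,4R)‑2‑hydroperoxy‑2,4‑dimethyl‑12‑phenyldodecanal | O=C[C@](C)(OO)C[C@H](C)CCCCCCCCc1ccccc1 | intermediate
12 | 3‑[(tert‑butyldimethylsilyl)oxy]propanal | O=CCCO[Si](C)(C)C(C)(C)C | starting material
13 | (triphenylphosphoranylidene)acetaldehyde | O=CC=P(c1ccccc1)(c1ccccc1)c1ccccc1 | starting material
14 | (2E)‑5‑[(tert‑butyldimethylsilyl)oxy]pent‑2‑enal | O=C/C=C/CCO[Si](C)(C)C(C)(C)C | intermediate
15 | peroxy dialdehyde, (2R,4R)‑2‑({(3S)‑5‑[(tert‑butyldimethylsilyl)oxy]‑1‑oxopentan‑3‑yl}peroxy)‑2,4‑dimethyl‑12‑phenyldodecanal (not isolated; formed as its enamine) | O=CC[C@H](CCO[Si](C)(C)C(C)(C)C)OO[C@@](C)(C=O)C[C@H](C)CCCCCCCCc1ccccc1 | intermediate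
16 | aldol adduct, (3S,6R)‑3‑{2‑[(tert‑butyldimethylsilyl)oxy]ethyl}‑5‑hydroxy‑6‑methyl‑6‑[(2R)‑2‑methyl‑10‑phenyldecyl]‑1,2‑dioxane‑4‑carbaldehyde (C4/C5 isomers; not isolated) | C[C@H](CCCCCCCCc1ccccc1)C[C@]1(C)C(O)C(C=O)[C@H](CCO[Si](C)(C)C(C)(C)C)OO1 | intermediate
17 | (3S,6R)‑3‑{2‑[(tert‑butyldimethylsilyl)oxy]ethyl}‑6‑methyl‑6‑[(2R)‑2‑methyl‑10‑phenyldecyl]‑3,6‑dihydro‑1,2‑dioxine‑4‑carbaldehyde | C[C@H](CCCCCCCCc1ccccc1)C[C@]1(C)C=C(C=O)[C@H](CCO[Si](C)(C)C(C)(C)C)OO1 | intermediate
18 | N'‑[(E)‑{(3S,6R)‑3‑{2‑[(tert‑butyldimethylsilyl)oxy]ethyl}‑6‑methyl‑6‑[(2R)‑2‑methyl‑10‑phenyldecyl]‑3,6‑dihydro‑1,2‑dioxin‑4‑yl}methylidene]‑4‑methylbenzenesulfonohydrazide | C[C@H](CCCCCCCCc1ccccc1)C[C@]1(C)C=C(/C=N/NS(=O)(=O)c2ccc(C)cc2)[C@H](CCO[Si](C)(C)C(C)(C)C)OO1 | intermediate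
19 | allylic diazene, tert‑butyl{2‑[(3S,6R)‑4‑(diazenylmethyl)‑6‑methyl‑6‑[(2R)‑2‑methyl‑10‑phenyldecyl]‑3,6‑dihydro‑1,2‑dioxin‑3‑yl]ethoxy}dimethylsilane (not isolated) | C[C@H](CCCCCCCCc1ccccc1)C[C@]1(C)C=C(CN=N)[C@H](CCO[Si](C)(C)C(C)(C)C)OO1 | intermediate
20 | tert‑butyldimethyl{2‑[(3S,6R)‑6‑methyl‑6‑[(2R)‑2‑methyl‑10‑phenyldecyl]‑4‑methylidene‑1,2‑dioxan‑3‑yl]ethoxy}silane | C[C@H](CCCCCCCCc1ccccc1)C[C@]1(C)CC(=C)[C@H](CCO[Si](C)(C)C(C)(C)C)OO1 | intermediate
21 | tert‑butyl{2‑[(3S,4S,6R)‑4,6‑dimethyl‑6‑[(2R)‑2‑methyl‑10‑phenyldecyl]‑1,2‑dioxan‑3‑yl]ethoxy}dimethylsilane | C[C@H](CCCCCCCCc1ccccc1)C[C@]1(C)C[C@H](C)[C@H](CCO[Si](C)(C)C(C)(C)C)OO1 | intermediate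
22 | 2‑[(3S,4S,6R)‑4,6‑dimethyl‑6‑[(2R)‑2‑methyl‑10‑phenyldecyl]‑1,2‑dioxan‑3‑yl]ethan‑1‑ol | C[C@H](CCCCCCCCc1ccccc1)C[C@]1(C)C[C@H](C)[C@H](CCO)OO1 | intermediate
23 | 2‑[(3S,4S,6R)‑4,6‑dimethyl‑6‑[(2R)‑2‑methyl‑10‑phenyldecyl]‑1,2‑dioxan‑3‑yl]acetic acid | C[C@H](CCCCCCCCc1ccccc1)C[C@]1(C)C[C@H](C)[C@H](CC(=O)O)OO1 | target

**Step count and risks**

Total step count: 14. Longest linear sequence: 13 (steps 1–7 and 9–14; step 8 makes the enal partner).

Steps most likely to fail:

Step 9 (proposed new method). The enamine formed after the peroxide conjugate addition may attack the O–O bond instead of the formyl group (epoxide formation with loss of the peroxide), the free hydroperoxy aldehyde may fragment under the amine, or the amine may open the product ring by proton abstraction at C3. The fallback uses known reactions one at a time, with the formyl group masked and the ring closed under acid instead of through an enamine. It sets out from 11, which with HC(OMe)3 and pyridinium tosylate in MeOH should give the dimethyl acetal (2R,4R)‑2‑hydroperoxy‑1,1‑dimethoxy‑2,4‑dimethyl‑12‑phenyldodecane F1. Amine‑catalysed enantioselective conjugate addition of this alkyl hydroperoxide to enal 14 (a diarylprolinol silyl ether and an acid co‑catalyst at low temperature, a known reaction type for enals) should give the β‑peroxy aldehyde (3S)‑5‑[(tert‑butyldimethylsilyl)oxy]‑3‑{[(2R,4R)‑1,1‑dimethoxy‑2,4‑dimethyl‑12‑phenyldodecan‑2‑yl]peroxy}pentanal F2. Brief treatment with TsOH in wet acetone should unmask the second formyl group (15) and effect the acid‑catalysed intramolecular aldol condensation, so that the sequence comes back to the route at 17.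

Step 7. The free α‑hydroperoxy aldehyde may cyclise to a hydroxy‑dioxetane and fragment with loss of the formyl carbon, or oligomerise through peroxy hemiacetals before it can be used. The fallback never forms a compound that has a hydroperoxy and a formyl group on the same carbon. It sets out from diol 10, whose hydroperoxy group is added first to enal 14 under the amine/acid conditions named above, to give (3S)‑5‑[(tert‑butyldimethylsilyl)oxy]‑3‑{[(2S,3R,5R)‑1,2‑dihydroxy‑3,5‑dimethyl‑13‑phenyltridecan‑3‑yl]peroxy}pentanal F3. Periodate cleavage of the diol in F3 then gives the dialkyl peroxide 15, where the sequence comes back to the route; pyrrolidinium acetate in CH2Cl2 at 0 °C should close 15 to 17.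

Step 11. The borane may reduce the O–O bond, or the acetate‑promoted elimination at 40 °C may trigger base‑induced ring opening of the dihydrodioxine before the diazene has formed. The fallback makes the same diazene by substitution at low temperature. It sets out from 17: Luche reduction (NaBH4, CeCl3·7H2O, MeOH, −40 °C) should give the allylic alcohol [(3S,6R)‑3‑{2‑[(tert‑butyldimethylsilyl)oxy]ethyl}‑6‑methyl‑6‑[(2R)‑2‑methyl‑10‑phenyldecyl]‑3,6‑dihydro‑1,2‑dioxin‑4‑yl]methanol F4. Mitsunobu reaction of F4 with 2‑nitrobenzenesulfonylhydrazide (PPh3, diethyl azodicarboxylate, THF, −30 °C) should give N‑{[(3S,6R)‑3‑{2‑[(tert‑butyldimethylsilyl)oxy]ethyl}‑6‑methyl‑6‑[(2R)‑2‑methyl‑10‑phenyldecyl]‑3,6‑dihydro‑1,2‑dioxin‑4‑yl]methyl}‑2‑nitrobenzenesulfonohydrazide F5. On warming to rt F5 loses the sulfinate to give diazene 19, where the sequence comes back to the route, and 19 loses N2 to give 20.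

Further compounds
F1 | step 9 | (2R,4R)‑2‑hydroperoxy‑1,1‑dimethoxy‑2,4‑dimethyl‑12‑phenyldodecane | COC(OC)[C@](C)(OO)C[C@H](C)CCCCCCCCc1ccccc1
F2 | step 9 | (3S)‑5‑[(tert‑butyldimethylsilyl)oxy]‑3‑{[(2R,4R)‑1,1‑dimethoxy‑2,4‑dimethyl‑12‑phenyldodecan‑2‑yl]peroxy}pentanal | O=CC[C@H](CCO[Si](C)(C)C(C)(C)C)OO[C@@](C)(C(OC)OC)C[C@H](C)CCCCCCCCc1ccccc1
F3 | step 7 | (3S)‑5‑[(tert‑butyldimethylsilyl)oxy]‑3‑{[(2S,3R,5R)‑1,2‑dihydroxy‑3,5‑dimethyl‑13‑phenyltridecan‑3‑yl]peroxy}pentanal | O=CC[C@H](CCO[Si](C)(C)C(C)(C)C)OO[C@@](C)([C@@H](O)CO)C[C@H](C)CCCCCCCCc1ccccc1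
F4 | step 11 | [(3S,6R)‑3‑{2‑[(tert‑butyldimethylsilyl)oxy]ethyl}‑6‑methyl‑6‑[(2R)‑2‑methyl‑10‑phenyldecyl]‑3,6‑dihydro‑1,2‑dioxin‑4‑yl]methanol | C[C@H](CCCCCCCCc1ccccc1)C[C@]1(C)C=C(CO)[C@H](CCO[Si](C)(C)C(C)(C)C)OO1
F5 | step 11 | N‑{[(3S,6R)‑3‑{2‑[(tert‑butyldimethylsilyl)oxy]ethyl}‑6‑methyl‑6‑[(2R)‑2‑methyl‑10‑phenyldecyl]‑3,6‑dihydro‑1,2‑dioxin‑4‑yl]methyl}‑2‑nitrobenzenesulfonohydrazide | C[C@H](CCCCCCCCc1ccccc1)C[C@]1(C)C=C(CN(N)S(=O)(=O)c2ccccc2[N+](=O)[O-])[C@H](CCO[Si](C)(C)C(C)(C)C)OO1
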